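## Retrosynthetic overview
1. The last step is hydrogenolysis of five benzyl ethers. The ester C–O bond is made by Mitsunobu coupling with inversion of a protected 2,4-dihydroxy-6-alkylbenzoic acid with the (S)-carbinol of the resorcinol half.
2. The carboxyl carbon comes from Vilsmeier–Haack formylation and Pinnick oxidation of the same 5-alkylresorcinol skeleton. Both halves therefore derive from one aldehyde, 8-[3,5-bis(benzyloxy)phenyl]octanal.
3. The key C–C bond (carbinol carbon to allyl CH2) is made by Brown asymmetric allylboration of that aldehyde, once with each enantiomer of B-allyldiisopinocampheylborane. The allyl group is then hydrogenated to propyl.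
4. The aldehyde comes from copper-catalysed coupling of 3,5-bis(benzyloxy)benzyl bromide with hept-6-enylmagnesium bromide, followed by hydroboration and oxidation.
5. No ring is formed. Both benzene rings are bought in as methyl 3,5-dihydroxybenzoate.

Assumption: CIP analysis of the given SMILES gives (R) at both carbinol centres, and salt-free 1 M pentane solutions of both enantiomers of B-allyldiisopinocampheylborane are bought as reagents.

## Route

Step 1
Reactants: 1 methyl 3,5-dihydroxybenzoate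
Product: 2 methyl 3,5-bis(benzyloxy)benzoate
Conditions: BnBr (2.3 equiv), K2CO3, acetone, reflux
Reagents that add atoms: benzyl bromide, BrCc1ccccc1
Why: In this Williamson ether synthesis the carbonate deprotonates only the two phenols, which are benzylated by SN2 while the ester is untouched.

Step 2
Reactants: 2 methyl 3,5-bis(benzyloxy)benzoate
Product: 3 [3,5-bis(benzyloxy)phenyl]methanol
Conditions: LiAlH4, THF, 0 °C → rt
Reagents that add atoms: none
Why: Hydride reduction of the ester gives the primary benzylic alcohol, and aryl benzyl ethers are inert to LiAlH4.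

Step 3
Reactants: 3 [3,5-bis(benzyloxy)phenyl]methanol
Product: 4 1,3-bis(benzyloxy)-5-(bromomethyl)benzene
Conditions: PBr3 (0.4 equiv), CH2Cl2, 0 °C → rt
Reagents that add atoms: phosphorus tribromide, BrP(Br)Br
Why: SN2 bromination of the benzylic alcohol through its phosphite ester is fast at low temperature and leaves the ethers alone.

Step 4
Reactants: 4 1,3-bis(benzyloxy)-5-(bromomethyl)benzene; 5 7-bromohept-1-ene
Product: 7 1,3-bis(benzyloxy)-5-(oct-7-en-1-yl)benzene, via hept-6-enylmagnesium bromide 6 (not isolated)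
Conditions: 5, Mg, cat. I2, THF, reflux → rt; then 4, Li2CuCl4 (3 mol %), THF, −10 °C → rt
Reagents that add atoms: magnesium, [Mg] (kept only in 6)
Why: Kochi-type copper-catalysed cross-coupling of a primary alkyl Grignard reagent with a reactive benzylic bromide forms the sp3–sp3 bond, the remote alkene is a spectator, and the hept-6-enyl radical cyclises too slowly to spoil Grignard formation.

Step 5
Reactants: 7 1,3-bis(benzyloxy)-5-(oct-7-en-1-yl)benzene
Product: 9 8-[3,5-bis(benzyloxy)phenyl]octan-1-ol, via B-alkyl-9-BBN adduct 8 (not isolated)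
Conditions: 9-BBN (0.5 M in THF), 0 °C → rt; then 3 M NaOH, 30% H2O2, 0 °C → rt
Reagents that add atoms: hydrogen peroxide, OO; 9-borabicyclo[3.3.1]nonane, B1C2CCCC1CCC2 (kept only in 8)
Why: Brown hydroboration–oxidation with the bulky 9-BBN adds to the terminal alkene with essentially complete anti-Markovnikov selectivity, and the C–B bond is oxidised to the primary alcohol.

Step 6
Reactants: 9 8-[3,5-bis(benzyloxy)phenyl]octan-1-ol
Product: 10 8-[3,5-bis(benzyloxy)phenyl]octanal
Conditions: Dess–Martin periodinane, CH2Cl2, 0 °C → rt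
Reagents that add atoms: none
Why: Dess–Martin oxidation stops cleanly at the aldehyde under neutral conditions and does not touch the electron-rich arene or the benzyl ethers.

Step 7
Reactants: 10 8-[3,5-bis(benzyloxy)phenyl]octanal
Product: 12 (4S)-11-[3,5-bis(benzyloxy)phenyl]undec-1-en-4-ol, via diisopinocampheylborinate 11 (not isolated)
Conditions: B-allyldiisopinocampheylborane derived from (−)-α-pinene (salt-free, 1 M in pentane, 1.3 equiv), Et2O, −100 °C; then 3 M NaOH, 30% H2O2, 0 °C → rt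
Reagents that add atoms: B-allyldiisopinocampheylborane from (−)-α-pinene, C=CCB([C@H]1C[C@H]2C[C@@H]([C@@H]1C)C2(C)C)[C@H]1C[C@H]2C[C@@H]([C@@H]1C)C2(C)C (allyl stays in 12; boron and the isopinocampheyl groups only in 11)
Why: Brown asymmetric allylboration runs through a chair Zimmerman–Traxler transition state in which the isopinocampheyl groups from (−)-α-pinene send the allyl group to the Re face of the aldehyde, setting the (S)-homoallylic carbinol (typically ≥96% ee under these conditions, checked as the Mosher ester), which has the spatial arrangement of the target's (R)-centre.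

Step 8
Reactants: 12 (4S)-11-[3,5-bis(benzyloxy)phenyl]undec-1-en-4-ol
Product: 13 (4R)-11-[3,5-bis(benzyloxy)phenyl]undecan-4-ol
Conditions: H2 (1 atm), RhCl(PPh3)3 (5 mol %), toluene/EtOH 1:1, rt
Reagents that add atoms: none
Why: Homogeneous Wilkinson hydrogenation saturates the unhindered terminal alkene without hydrogenolysing benzyl ethers, no bond at the stereocentre is touched, and the descriptor changes from S to R only because propyl ranks below the long chain.

Step 9
Reactants: 13 (4R)-11-[3,5-bis(benzyloxy)phenyl]undecan-4-ol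
Product: 15 1,3-bis(benzyloxy)-5-[(8R)-8-(benzyloxy)undecyl]benzene, via sodium alkoxide 14 (not isolated)
Conditions: NaH, THF/DMF, 0 °C; then BnBr, Bu4NI (cat.), rt
Reagents that add atoms: benzyl bromide, BrCc1ccccc1; sodium hydride, [Na+].[H-] (sodium kept only in 14)
Why: Williamson benzylation at oxygen leaves the C–O bond of the stereocentre intact and installs a group that survives the next two steps and falls off in the final hydrogenolysis.

Step 10
Reactants: 15 1,3-bis(benzyloxy)-5-[(8R)-8-(benzyloxy)undecyl]benzene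
Product: 17 2,4-bis(benzyloxy)-6-[(8R)-8-(benzyloxy)undecyl]benzaldehyde, via aryl iminium chloride 16 (not isolated)
Conditions: POCl3, DMF, 0 → 75 °C; then aq. NaOAc, rt
Reagents that add atoms: N,N-dimethylformamide, CN(C)C=O (formyl carbon); water, O (aldehyde oxygen); phosphoryl chloride, O=P(Cl)(Cl)Cl (chloride kept only in 16)
Why: Vilsmeier–Haack formylation of a 5-alkylresorcinol diether goes to the position ortho to the alkyl chain and para to one benzyloxy group, because the site between the two benzyloxy groups is more crowded, and the unactivated benzyl rings and the alkyl benzyl ether do not react.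

Step 11
Reactants: 17 2,4-bis(benzyloxy)-6-[(8R)-8-(benzyloxy)undecyl]benzaldehyde
Product: 18 2,4-bis(benzyloxy)-6-[(8R)-8-(benzyloxy)undecyl]benzoic acid
Conditions: NaClO2, NaH2PO4, 2-methylbut-2-ene (large excess), t-BuOH/THF/H2O, rt
Reagents that add atoms: sodium chlorite, [Na+].[O-]Cl=O
Why: Pinnick oxidation converts the hindered aryl aldehyde into the acid under buffered conditions, and the alkene scavenger traps HOCl before it can chlorinate the electron-rich ring.

Step 12
Reactants: 10 8-[3,5-bis(benzyloxy)phenyl]octanal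
Product: 20 (4R)-11-[3,5-bis(benzyloxy)phenyl]undec-1-en-4-ol, via diisopinocampheylborinate 19 (not isolated)
Conditions: B-allyldiisopinocampheylborane derived from (+)-α-pinene (salt-free, 1 M in pentane, 1.3 equiv), Et2O, −100 °C; then 3 M NaOH, 30% H2O2, 0 °C → rt
Reagents that add atoms: B-allyldiisopinocampheylborane from (+)-α-pinene, C=CCB([C@@H]1C[C@@H]2C[C@H]([C@H]1C)C2(C)C)[C@@H]1C[C@@H]2C[C@H]([C@H]1C)C2(C)C (allyl stays in 20; boron and the isopinocampheyl groups only in 19)
Why: This Brown asymmetric allylboration uses the mirror-image reagent, which delivers the allyl group to the Si face through the same chair transition state and sets the (R)-homoallylic carbinol needed for a coupling that inverts.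

Step 13
Reactants: 20 (4R)-11-[3,5-bis(benzyloxy)phenyl]undec-1-en-4-ol
Product: 21 (4S)-11-[3,5-bis(benzyloxy)phenyl]undecan-4-ol
Conditions: H2 (1 atm), RhCl(PPh3)3 (5 mol %), toluene/EtOH 1:1, rt
Reagents that add atoms: none
Why: Wilkinson hydrogenation reduces only the terminal alkene, the stereocentre is untouched, and its descriptor changes from R to S purely through the priority switch.

Step 14
Reactants: 18 2,4-bis(benzyloxy)-6-[(8R)-8-(benzyloxy)undecyl]benzoic acid; 21 (4S)-11-[3,5-bis(benzyloxy)phenyl]undecan-4-ol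
Product: 23 (4R)-11-[3,5-bis(benzyloxy)phenyl]undecan-4-yl 2,4-bis(benzyloxy)-6-[(8R)-8-(benzyloxy)undecyl]benzoate, via alkoxyphosphonium carboxylate 22 (not isolated)
Conditions: PPh3, DIAD, toluene, 0 °C → rt
Reagents that add atoms: triphenylphosphine, c1ccc(cc1)P(c1ccccc1)c1ccccc1 (kept only in 22)
Why: In the Mitsunobu esterification the doubly ortho-substituted acid acts only as a carboxylate nucleophile, so its hindered carbonyl is never attacked, and SN2 displacement at the activated carbinol inverts (S) to the required (R).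

Step 15
Reactants: 23 (4R)-11-[3,5-bis(benzyloxy)phenyl]undecan-4-yl 2,4-bis(benzyloxy)-6-[(8R)-8-(benzyloxy)undecyl]benzoate
Product: 24 integracin B
Conditions: H2 (1 atm), 10% Pd/C, EtOAc/EtOH, rt
Reagents that add atoms: none
Why: Catalytic hydrogenolysis cleaves the four aryl benzyl ethers and the alkyl benzyl ether in one operation, while the secondary alkyl benzoate and both saturated stereocentres are inert.

## Compound list
1 | methyl 3,5-dihydroxybenzoate | COC(=O)c1cc(O)cc(O)c1 | starting material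
2 | methyl 3,5-bis(benzyloxy)benzoate | COC(=O)c1cc(OCc2ccccc2)cc(OCc2ccccc2)c1 | intermediate
3 | [3,5-bis(benzyloxy)phenyl]methanol | OCc1cc(OCc2ccccc2)cc(OCc2ccccc2)c1 | intermediate
4 | 1,3-bis(benzyloxy)-5-(bromomethyl)benzene | BrCc1cc(OCc2ccccc2)cc(OCc2ccccc2)c1 | intermediate
5 | 7-bromohept-1-ene | C=CCCCCCBr | starting material
6 | hept-6-enylmagnesium bromide | C=CCCCCC[Mg]Br | intermediate (not isolated)
7 | 1,3-bis(benzyloxy)-5-(oct-7-en-1-yl)benzene | C=CCCCCCCc1cc(OCc2ccccc2)cc(OCc2ccccc2)c1 | intermediate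
8 | 9-{8-[3,5-bis(benzyloxy)phenyl]octyl}-9-borabicyclo[3.3.1]nonane | C(CCCCCCCc1cc(OCc2ccccc2)cc(OCc2ccccc2)c1)B1C2CCCC1CCC2 | intermediate (not isolated)
9 | 8-[3,5-bis(benzyloxy)phenyl]octan-1-ol | OCCCCCCCCc1cc(OCc2ccccc2)cc(OCc2ccccc2)c1 | intermediate
10 | 8-[3,5-bis(benzyloxy)phenyl]octanal | O=CCCCCCCCc1cc(OCc2ccccc2)cc(OCc2ccccc2)c1 | intermediate
11 | (4S)-11-[3,5-bis(benzyloxy)phenyl]undec-1-en-4-yl diisopinocampheylborinate, isopinocampheyl groups from (−)-α-pinene | C=CC[C@@H](OB([C@H]1C[C@H]2C[C@@H]([C@@H]1C)C2(C)C)[C@H]1C[C@H]2C[C@@H]([C@@H]1C)C2(C)C)CCCCCCCc1cc(OCc2ccccc2)cc(OCc2ccccc2)c1 | intermediate (not isolated)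
12 | (4S)-11-[3,5-bis(benzyloxy)phenyl]undec-1-en-4-ol | C=CC[C@@H](O)CCCCCCCc1cc(OCc2ccccc2)cc(OCc2ccccc2)c1 | intermediate
13 | (4R)-11-[3,5-bis(benzyloxy)phenyl]undecan-4-ol | CCC[C@@H](O)CCCCCCCc1cc(OCc2ccccc2)cc(OCc2ccccc2)c1 | intermediate
14 | sodium (4R)-11-[3,5-bis(benzyloxy)phenyl]undecan-4-olate | CCC[C@@H]([O-])CCCCCCCc1cc(OCc2ccccc2)cc(OCc2ccccc2)c1.[Na+] | intermediate (not isolated)
15 | 1,3-bis(benzyloxy)-5-[(8R)-8-(benzyloxy)undecyl]benzene | CCC[C@@H](OCc1ccccc1)CCCCCCCc1cc(OCc2ccccc2)cc(OCc2ccccc2)c1 | intermediate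
16 | {2,4-bis(benzyloxy)-6-[(8R)-8-(benzyloxy)undecyl]benzylidene}dimethyliminium chloride | CCC[C@@H](OCc1ccccc1)CCCCCCCc1cc(OCc2ccccc2)cc(OCc2ccccc2)c1C=[N+](C)C.[Cl-] | intermediate (not isolated)
17 | 2,4-bis(benzyloxy)-6-[(8R)-8-(benzyloxy)undecyl]benzaldehyde | CCC[C@@H](OCc1ccccc1)CCCCCCCc1cc(OCc2ccccc2)cc(OCc2ccccc2)c1C=O | intermediate
18 | 2,4-bis(benzyloxy)-6-[(8R)-8-(benzyloxy)undecyl]benzoic acid | CCC[C@@H](OCc1ccccc1)CCCCCCCc1cc(OCc2ccccc2)cc(OCc2ccccc2)c1C(=O)O | intermediate
19 | (4R)-11-[3,5-bis(benzyloxy)phenyl]undec-1-en-4-yl diisopinocampheylborinate, isopinocampheyl groups from (+)-α-pinene | C=CC[C@H](OB([C@@H]1C[C@@H]2C[C@H]([C@H]1C)C2(C)C)[C@@H]1C[C@@H]2C[C@H]([C@H]1C)C2(C)C)CCCCCCCc1cc(OCc2ccccc2)cc(OCc2ccccc2)c1 | intermediate (not isolated)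
20 | (4R)-11-[3,5-bis(benzyloxy)phenyl]undec-1-en-4-ol | C=CC[C@H](O)CCCCCCCc1cc(OCc2ccccc2)cc(OCc2ccccc2)c1 | intermediate
21 | (4S)-11-[3,5-bis(benzyloxy)phenyl]undecan-4-ol | CCC[C@H](O)CCCCCCCc1cc(OCc2ccccc2)cc(OCc2ccccc2)c1 | intermediate
22 | {(4S)-11-[3,5-bis(benzyloxy)phenyl]undecan-4-yloxy}triphenylphosphonium 2,4-bis(benzyloxy)-6-[(8R)-8-(benzyloxy)undecyl]benzoate | CCC[C@H](O[P+](c1ccccc1)(c1ccccc1)c1ccccc1)CCCCCCCc1cc(OCc2ccccc2)cc(OCc2ccccc2)c1.CCC[C@@H](OCc1ccccc1)CCCCCCCc1cc(OCc2ccccc2)cc(OCc2ccccc2)c1C(=O)[O-] | intermediate (not isolated)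
23 | (4R)-11-[3,5-bis(benzyloxy)phenyl]undecan-4-yl 2,4-bis(benzyloxy)-6-[(8R)-8-(benzyloxy)undecyl]benzoate | CCC[C@@H](OCc1ccccc1)CCCCCCCc1cc(OCc2ccccc2)cc(OCc2ccccc2)c1C(=O)O[C@H](CCC)CCCCCCCc1cc(OCc2ccccc2)cc(OCc2ccccc2)c1 | intermediate
24 | integracin B, (4R)-11-(3,5-dihydroxyphenyl)undecan-4-yl 2,4-dihydroxy-6-[(8R)-8-hydroxyundecyl]benzoate | CCC[C@@H](O)CCCCCCCc1cc(O)cc(O)c1C(=O)O[C@H](CCC)CCCCCCCc1cc(O)cc(O)c1 | target

## Step count and risks
Total step count: 15.
Longest linear sequence: 13 steps (steps 1–11, 14 and 15). Steps 12 and 13 form the side branch from 10.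

**Step 4 (copper-catalysed benzyl–alkyl coupling).**
- Risk: Wurtz-type homocoupling of 4 to the bibenzyl, and incomplete coupling.
- Range: the fallback sets out from 4 and comes back at 7. It replaces the organometallic coupling by carbanion alkylation.
- Sodium benzenesulfinate in DMF turns 4 into 1,3-bis(benzyloxy)-5-[(phenylsulfonyl)methyl]benzene F1.
- n-BuLi in THF at −78 °C and alkylation of the sulfonyl carbanion with 5 give racemic 1,3-bis(benzyloxy)-5-[1-(phenylsulfonyl)oct-7-en-1-yl]benzene F2.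
- Mg turnings in MeOH remove the sulfonyl group, erase that centre and deliver 7.

**Step 7 (allylboration, together with its mirror image, step 12).**
- Risk: the reaction itself is dependable, but an unbranched aldehyde may give less than about 95% ee. The resulting remote diastereomers of 23 and 24 cannot be separated.
- Range: the fallback sets out from 10 and comes back at 13. It sets the centre by asymmetric hydrogenation.
- Roskamp homologation of 10 with ethyl diazoacetate and SnCl2 (cat.) in CH2Cl2 gives ethyl 10-[3,5-bis(benzyloxy)phenyl]-3-oxodecanoate F3.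
- Noyori hydrogenation with RuCl2[(S)-BINAP] under H2 (4 atm) in EtOH at 80 °C gives ethyl (3S)-10-[3,5-bis(benzyloxy)phenyl]-3-hydroxydecanoate F4, usually in ≥98% ee and with the benzyl ethers intact.
- LiAlH4 gives (3S)-10-[3,5-bis(benzyloxy)phenyl]decane-1,3-diol F5.
- TsCl (1.05 equiv) and Et3N at 0 °C tosylate only the primary hydroxyl, giving (3S)-10-[3,5-bis(benzyloxy)phenyl]-3-hydroxydecyl 4-methylbenzenesulfonate F6.
- Me2CuLi (from MeLi and CuI) in Et2O displaces the tosylate and gives 13. The descriptor changes only through the priority switch.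
- With RuCl2[(R)-BINAP] the same sequence from F3 comes back at 21. It runs through ethyl (3R)-10-[3,5-bis(benzyloxy)phenyl]-3-hydroxydecanoate F7, (3R)-10-[3,5-bis(benzyloxy)phenyl]decane-1,3-diol F8 and (3R)-10-[3,5-bis(benzyloxy)phenyl]-3-hydroxydecyl 4-methylbenzenesulfonate F9.

**Step 14 (Mitsunobu coupling).**
- Risk: sluggish displacement at a carbinol flanked by two chains, elimination to alkenes, and difficult removal of phosphine oxide from a greasy product.
- Range: the fallback sets out from 18 and comes back at 23. It uses acyl transfer with retention in place of SN2 with inversion.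
- Oxalyl chloride with catalytic DMF in CH2Cl2 gives 2,4-bis(benzyloxy)-6-[(8R)-8-(benzyloxy)undecyl]benzoyl chloride F10.
- F10 is added in THF at 0 °C to the sodium alkoxide 14, made from the (R)-alcohol 13 with NaH. The C–O bond of the carbinol is not broken, so (R) is kept and 23 results.
- Steps 12 and 13 then drop out.

## Further compounds
F1 | step 4 | 1,3-bis(benzyloxy)-5-[(phenylsulfonyl)methyl]benzene | O=S(=O)(Cc1cc(OCc2ccccc2)cc(OCc2ccccc2)c1)c1ccccc1
F2 | step 4 | 1,3-bis(benzyloxy)-5-[1-(phenylsulfonyl)oct-7-en-1-yl]benzene (racemic) | C=CCCCCCC(c1cc(OCc2ccccc2)cc(OCc2ccccc2)c1)S(=O)(=O)c1ccccc1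
F3 | step 7 | ethyl 10-[3,5-bis(benzyloxy)phenyl]-3-oxodecanoate | CCOC(=O)CC(=O)CCCCCCCc1cc(OCc2ccccc2)cc(OCc2ccccc2)c1
F4 | step 7 | ethyl (3S)-10-[3,5-bis(benzyloxy)phenyl]-3-hydroxydecanoate | CCOC(=O)C[C@@H](O)CCCCCCCc1cc(OCc2ccccc2)cc(OCc2ccccc2)c1
F5 | step 7 | (3S)-10-[3,5-bis(benzyloxy)phenyl]decane-1,3-diol | OCC[C@@H](O)CCCCCCCc1cc(OCc2ccccc2)cc(OCc2ccccc2)c1
F6 | step 7 | (3S)-10-[3,5-bis(benzyloxy)phenyl]-3-hydroxydecyl 4-methylbenzenesulfonate | Cc1ccc(cc1)S(=O)(=O)OCC[C@@H](O)CCCCCCCc1cc(OCc2ccccc2)cc(OCc2ccccc2)c1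
F7 | step 7 | ethyl (3R)-10-[3,5-bis(benzyloxy)phenyl]-3-hydroxydecanoate | CCOC(=O)C[C@H](O)CCCCCCCc1cc(OCc2ccccc2)cc(OCc2ccccc2)c1
F8 | step 7 | (3R)-10-[3,5-bis(benzyloxy)phenyl]decane-1,3-diol | OCC[C@H](O)CCCCCCCc1cc(OCc2ccccc2)cc(OCc2ccccc2)c1
F9 | step 7 | (3R)-10-[3,5-bis(benzyloxy)phenyl]-3-hydroxydecyl 4-methylbenzenesulfonate | Cc1ccc(cc1)S(=O)(=O)OCC[C@H](O)CCCCCCCc1cc(OCc2ccccc2)cc(OCc2ccccc2)c1
F10 | step 14 | 2,4-bis(benzyloxy)-6-[(8R)-8-(benzyloxy)undecyl]benzoyl chloride | CCC[C@@H](OCc1ccccc1)CCCCCCCc1cc(OCc2ccccc2)cc(OCc2ccccc2)c1C(=O)Cl
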